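**Plan**
Chain numbering: C1 is the CH2 on the guaiacyl ring (4-hydroxy-3-methoxyphenyl), C3 the ketone, C4=C5 the alkene, C7 the CH2 on the syringyl ring (4-hydroxy-3,5-dimethoxyphenyl).
Retrosynthesis: the C3(acyl)–C4(vinyl) bond is cut first, giving the S-2-pyridyl thioester of dihydroferulic acid and 4-(but-3-ynyl)-2,6-dimethoxyphenol; the alkyne is then traced back through a C7 carbinol to syringaldehyde and a propargyl unit (C6–C7 bond).
Enabling feature: in the C3(=O)–C4H=C5H–C6 enone, C4 carries only hydrogen and C5 one alkyl chain, so the unit is the linear hydroacylation retron of a terminal alkyne C4≡C5. The two aromatic rings carry only OH and OMe groups, which a Ni(0)/Zn/water cycle should tolerate, so no protecting group is planned.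
Forward: syringaldehyde is propargylated and the benzylic alcohol removed (2 steps); dihydroferulic acid is activated as its S-2-pyridyl thioester (1 step); the chain is joined last by nickel-catalysed reductive anti-Markovnikov hydroacylation, in which the pyridylthio activating group leaves. No ring is formed.
Stereochemistry: the E geometry of C4=C5 comes from syn acylnickelation of the alkyne followed by stereoretentive protonolysis; the racemic carbinol centre made in step 1 is erased in step 2.

Key step: step 4

Remark: the target has no stereogenic centre; its only stereo-element is the E-configured C4=C5 double bond, so the route is designed to give that single geometric isomer.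

**Route**

Step 1
Reactants: 1 syringaldehyde (4-hydroxy-3,5-dimethoxybenzaldehyde); 2 propargyl bromide (3-bromoprop-1-yne)
Product: 4 rac-1-(4-hydroxy-3,5-dimethoxyphenyl)but-3-yn-1-ol, via allenylzinc bromide 3 (not isolated)
Conditions: Zn dust (2.5 equiv), 2 (2 equiv), THF/sat. aq. NH4Cl, 0 °C to rt
Reagents that add atoms: none
Why: Zinc Barbier propargylation: zinc inserts into the C–Br bond of 2 to give allenylzinc bromide 3, which should add to the aldehyde through a cyclic SE2' transition state to give the homopropargylic alcohol; the weakly acidic aqueous medium keeps the phenol protonated and tolerated, and the new carbinol centre is racemic and is removed in step 2.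

Step 2
Reactants: 4 rac-1-(4-hydroxy-3,5-dimethoxyphenyl)but-3-yn-1-ol
Product: 6 alkyne 4-(but-3-yn-1-yl)-2,6-dimethoxyphenol, via p-quinone methide 5 (not isolated)
Conditions: Et3SiH (3 equiv), TFA (5 equiv), CH2Cl2, 0 °C
Reagents that add atoms: none
Why: Ionic hydrogenation (Et3SiH/TFA deoxygenation of an electron-rich benzylic alcohol): acid ionises the carbinol to the para-hydroxybenzylic cation (O-protonated quinone methide 5), which should be captured by hydride from triethylsilane; any enyne formed by reversible proton loss is re-protonated to the same cation, and the terminal alkyne is inert to silane/TFA at 0 °C.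

Step 3
Reactants: 7 3-(4-hydroxy-3-methoxyphenyl)propanoic acid (dihydroferulic acid)
Product: 9 S-(pyridin-2-yl) 3-(4-hydroxy-3-methoxyphenyl)propanethioate, via acyloxyphosphonium salt 8 (not isolated)
Conditions: 2,2'-dipyridyl disulfide (1.2 equiv), PPh3 (1.2 equiv), MeCN, rt
Reagents that add atoms: 2,2'-dipyridyl disulfide, c1ccc(SSc2ccccn2)nc1
Why: Mukaiyama redox condensation (PPh3/2,2'-dipyridyl disulfide thioesterification): the carboxylate is activated as acyloxyphosphonium salt 8 and attacked at the acyl carbon by pyridine-2-thiolate, driven by P=O formation; without base the soft thiolate should outcompete the phenol, as in the preparation of pyridyl thioesters of hydroxy acids.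

Step 4
Reactants: 9 S-(pyridin-2-yl) 3-(4-hydroxy-3-methoxyphenyl)propanethioate; 6 alkyne 4-(but-3-yn-1-yl)-2,6-dimethoxyphenol
Product: 12 (E)-1-(4-hydroxy-3-methoxyphenyl)-7-(4-hydroxy-3,5-dimethoxyphenyl)hept-4-en-3-one, via acylnickel(II) thiolate 10 (not isolated), via alkenylnickel(II) thiolate 11 (not isolated)
Conditions: Ni(ClO4)2·6H2O (10 mol %), Zn dust (2 equiv), ZnCl2 (1 equiv), H2O (2 equiv), degassed DME, rt
Reagents that add atoms: none
Why: Ni(0), formed from the Ni(II) salt and Zn, should insert into the C(acyl)–S bond of 9 with assistance from the pyridyl nitrogen to give acylnickel 10; the terminal alkyne of 6 then undergoes syn migratory insertion with the acyl group delivered to the unsubstituted alkyne carbon (future C4) to give alkenylnickel 11, whose C–Ni bond is protonated by water with retention while Zn returns Ni(II) to Ni(0). The closest known reaction type is the nickel-catalysed reductive anti-Markovnikov hydroacylation of terminal alkynes with S-2-pyridyl thioesters, an aldehyde-free alkyne hydroacylation. No ring is closed. No stereocentre is formed; the E geometry of C4=C5 follows from syn acylnickelation and stereoretentive protonolysis, which place the ketone and the CH2CH2Ar chain trans. The step needs linear regioselectivity, secured by the steric difference between the CH terminus and the substituted carbon of the monosubstituted alkyne, and chemoselectivity for the thioester over the two phenols, secured by N,S-chelation-assisted oxidative addition at room temperature, where the phenolic O–H bonds act only as further proton donors and acyl decarbonylation is slow.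

**Compound list**
1 | syringaldehyde (4-hydroxy-3,5-dimethoxybenzaldehyde) | COc1cc(C=O)cc(OC)c1O | starting material
2 | propargyl bromide (3-bromoprop-1-yne) | C#CCBr | starting material
3 | allenylzinc bromide (propa-1,2-dienylzinc bromide) | C=C=C[Zn]Br | intermediate
4 | rac-1-(4-hydroxy-3,5-dimethoxyphenyl)but-3-yn-1-ol | C#CCC(O)c1cc(OC)c(O)c(OC)c1 | intermediate
5 | p-quinone methide 4-(but-3-yn-1-ylidene)-2,6-dimethoxycyclohexa-2,5-dien-1-one (under TFA present as its O-protonated form, the 4-hydroxybenzylic cation) | C#CCC=C1C=C(OC)C(=O)C(OC)=C1 | intermediate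
6 | 4-(but-3-yn-1-yl)-2,6-dimethoxyphenol | C#CCCc1cc(OC)c(O)c(OC)c1 | intermediate
7 | 3-(4-hydroxy-3-methoxyphenyl)propanoic acid (dihydroferulic acid) | COc1cc(CCC(=O)O)ccc1O | starting material
8 | [3-(4-hydroxy-3-methoxyphenyl)propanoyloxy]triphenylphosphonium pyridine-2-thiolate | COc1cc(CCC(=O)O[P+](c2ccccc2)(c2ccccc2)c2ccccc2)ccc1O.[S-]c1ccccn1 | intermediate
9 | S-(pyridin-2-yl) 3-(4-hydroxy-3-methoxyphenyl)propanethioate | COc1cc(CCC(=O)Sc2ccccn2)ccc1O | intermediate
10 | [3-(4-hydroxy-3-methoxyphenyl)propanoyl]nickel(II) pyridine-2-thiolate (solvent ligands omitted) | COc1cc(CCC(=O)[Ni]Sc2ccccn2)ccc1O | intermediate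
11 | alkenylnickel(II) pyridine-2-thiolate from syn acylnickelation, acyl and Ni cis (solvent ligands omitted) | COc1cc(CCC(=O)/C=C(/CCc2cc(OC)c(O)c(OC)c2)[Ni]Sc2ccccn2)ccc1O | intermediate
12 | (E)-1-(4-hydroxy-3-methoxyphenyl)-7-(4-hydroxy-3,5-dimethoxyphenyl)hept-4-en-3-one | COc1cc(CCC(=O)/C=C/CCc2cc(OC)c(O)c(OC)c2)ccc1O | target

**Summary**
Total step count: 4. Longest linear sequence: 3 steps (1 → 4 → 6 → 12); the thioester arm is one step from 7.

**Steps most likely to fail**

1. Step 4 (key coupling). What may go wrong:
- transfer of the activated acyl group to a phenolic oxygen under Zn(II) activation, giving oligo-esters;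
- nickel-mediated oligomerisation or cyclotrimerisation of the terminal alkyne;
- loss of linear regioselectivity, or conjugate addition of the released thiolate to the enone.

The fallback sets out from 6 and 7 and returns at 12, using stoichiometric hydrozirconation and acylation on silyl-protected partners. Compound 6 is silylated (TBSCl, imidazole, DMF, rt) to tert-butyl[4-(but-3-yn-1-yl)-2,6-dimethoxyphenoxy]dimethylsilane F1. Compound 7 is bis-silylated (TBSCl 2.2 equiv, imidazole, DMF) to tert-butyldimethylsilyl 3-{4-[(tert-butyldimethylsilyl)oxy]-3-methoxyphenyl}propanoate F2, which oxalyl chloride with catalytic DMF (CH2Cl2, 0 °C to rt) should convert directly into 3-{4-[(tert-butyldimethylsilyl)oxy]-3-methoxyphenyl}propanoyl chloride F3. Hydrozirconation of F1 with the Schwartz reagent Cp2Zr(H)Cl (THF, rt) should give, by syn anti-Markovnikov Zr–H addition, the (E)-alkenylzirconocene chloride F4. CuBr·SMe2-catalysed acylation of F4 with F3 should then give (E)-1-{4-[(tert-butyldimethylsilyl)oxy]-3-methoxyphenyl}-7-{4-[(tert-butyldimethylsilyl)oxy]-3,5-dimethoxyphenyl}hept-4-en-3-one F5. Desilylation with AcOH-buffered TBAF (THF, 0 °C) returns to 12.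

2. Step 2 (ionic deoxygenation). What may go wrong: the benzylic cation loses a proton to a conjugated enyne that polymerises, or alkylates a second electron-rich syringyl ring, before hydride capture.

The fallback sets out from 4 and returns at 6, replacing the cationic silane reduction by a base-triggered 1,6-elimination and borohydride 1,6-addition. Compound 4 is acetylated (Ac2O, pyridine, cat. DMAP) to 4-[1-(acetyloxy)but-3-yn-1-yl]-2,6-dimethoxyphenyl acetate F6. Treatment with NaBH4 in MeOH/THF (0 °C to rt) should cleave the aryl acetate, expel the benzylic acetate from the phenoxide to form quinone methide 5, and reduce 5 at once by 1,6-hydride addition to 6.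

3. Step 1 (Barbier propargylation). What may go wrong: slow addition to the electron-rich aldehyde that carries an acidic para-hydroxy group, and propargyl/allenyl scrambling that gives the allenyl carbinol.

The fallback sets out from 1 and returns at 6, avoiding both the organozinc addition and the benzylic deoxygenation. Wittig olefination of 1 with ethyl (triphenylphosphoranylidene)acetate (toluene, 80 °C) should give ethyl (E)-3-(4-hydroxy-3,5-dimethoxyphenyl)prop-2-enoate F7. Hydrogenation (H2, Pd/C, EtOAc) gives ethyl 3-(4-hydroxy-3,5-dimethoxyphenyl)propanoate F8. DIBAL-H (2.2 equiv, CH2Cl2, −78 °C) gives 3-(4-hydroxy-3,5-dimethoxyphenyl)propanal F9. Ohira–Bestmann homologation (dimethyl (1-diazo-2-oxopropyl)phosphonate, K2CO3, MeOH, rt) then gives 6.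

**Further compounds**
F1 | step 4 | tert-butyl[4-(but-3-yn-1-yl)-2,6-dimethoxyphenoxy]dimethylsilane | C#CCCc1cc(OC)c(O[Si](C)(C)C(C)(C)C)c(OC)c1
F2 | step 4 | tert-butyldimethylsilyl 3-{4-[(tert-butyldimethylsilyl)oxy]-3-methoxyphenyl}propanoate | COc1cc(CCC(=O)O[Si](C)(C)C(C)(C)C)ccc1O[Si](C)(C)C(C)(C)C
F3 | step 4 | 3-{4-[(tert-butyldimethylsilyl)oxy]-3-methoxyphenyl}propanoyl chloride | COc1cc(CCC(=O)Cl)ccc1O[Si](C)(C)C(C)(C)C
F4 | step 4 | (E)-alkenylzirconocene chloride from F1 (Cp rings drawn η1) | Cl[Zr](/C=C/CCc1cc(OC)c(O[Si](C)(C)C(C)(C)C)c(OC)c1)(C1C=CC=C1)C1C=CC=C1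
F5 | step 4 | (E)-1-{4-[(tert-butyldimethylsilyl)oxy]-3-methoxyphenyl}-7-{4-[(tert-butyldimethylsilyl)oxy]-3,5-dimethoxyphenyl}hept-4-en-3-one | COc1cc(CCC(=O)/C=C/CCc2cc(OC)c(O[Si](C)(C)C(C)(C)C)c(OC)c2)ccc1O[Si](C)(C)C(C)(C)C
F6 | step 2 | 4-[1-(acetyloxy)but-3-yn-1-yl]-2,6-dimethoxyphenyl acetate | C#CCC(OC(C)=O)c1cc(OC)c(OC(C)=O)c(OC)c1
F7 | step 1 | ethyl (E)-3-(4-hydroxy-3,5-dimethoxyphenyl)prop-2-enoate | CCOC(=O)/C=C/c1cc(OC)c(O)c(OC)c1
F8 | step 1 | ethyl 3-(4-hydroxy-3,5-dimethoxyphenyl)propanoate | CCOC(=O)CCc1cc(OC)c(O)c(OC)c1
F9 | step 1 | 3-(4-hydroxy-3,5-dimethoxyphenyl)propanal | O=CCCc1cc(OC)c(O)c(OC)c1
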